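**Plan**

1. Retrosynthetic cuts: the caffeate C=C and the C15–O ester (Knoevenagel–Doebner on a malonic half-ester); C13–C14 (nickel-catalysed enantioconvergent alkylation); C4–CH3 (enolate methylation); C5–C6 and C9–C10 together (Diels–Alder that forms ring B); the C9–C11 link and the diene (carbomagnesiation, Sonogashira).
2. Forward order: ring A enone 4 (enamine Michael, aldol) → ring B by [4+2] with dienyne 11 → C1 deoxygenation → allylic chloride → C13–C14 coupling → saturation of C11=C12 → exocyclic methylene by reductive transposition of a C17 enal → C4 methylation and oxidation to the acid → C15 alcohol → caffeate.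
3. Stereochemistry: C4 of 4 comes from the prolinol catalyst and sends the diene to the opposite face; suprafacial endo addition puts H5, CH3-20 and H9 on one face (cis-decalin, C11 trans to CH3-20); C4 is then re-set by equatorial methylation; C13 comes from the chiral nickel catalyst.
4. Enabling feature: C13 is a methyl-bearing CH next to C12. A temporary C11=C12 double bond makes C11–C12–C13 a 1,3-disubstituted allyl unit whose C11 end is blocked by ring B carbon C9 and whose C13 end carries only CH3-16, so a racemic C13 chloride can be alkylated at C13 alone under catalyst control. C14–C15 enter as a two-carbon zinc reagent with C15 as a dioxolane.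
5. Helpers removed later: C11=C12 (hydrogenation), the dioxolane (hydrolysis, reduction), the C17 oxygen (becomes =CH2), the C1 ketone (reduction to CH2).

Key step: step 11

Remark on the structure: the SMILES encodes (4S,5S,9R,10R,13S) in labdane numbering, i.e. a cis-fused decalin with H5, H9, CH3-20 and the C4 carboxyl on one face (called β) and the C9 side chain and CH3-18 on the other (α); the route is built for this diastereomer. Labdane locants are used throughout (ring A = C1–C5, C10; ring B = C5–C10; C17 on C8; C19 the oxygenated carbon on C4).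

Remark on the catalysts: the senses of induction in steps 1 and 11 are taken from the accepted models for these catalyst classes; if either proved opposite, the mirror-image catalyst would be used with no other change.

**Step 1**
Reactants: 1 3-[(tert-butyldiphenylsilyl)oxy]propanal; 2 pent-1-en-3-one
Product: 3 (2R)-2-{[(tert-butyldiphenylsilyl)oxy]methyl}-5-oxoheptanal
Conditions: (R)-2-(methoxydiphenylmethyl)pyrrolidine (5 mol%), ethyl 3,4-dihydroxybenzoate (20 mol%), neat, 4 °C
Reagents that add atoms: none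
Why: Enamine-catalysed asymmetric Michael addition; the diphenylmethoxymethyl group shields one face of the (E)-enamine so the enone adds to the other, which sets the future C4 centre.

**Step 2**
Reactants: 3 (2R)-2-{[(tert-butyldiphenylsilyl)oxy]methyl}-5-oxoheptanal
Product: 4 (4S)-4-{[(tert-butyldiphenylsilyl)oxy]methyl}-2-methylcyclohex-2-en-1-one
Conditions: 0.1 M aq. KOH, Bu4NOH (cat.), Et2O–THF, 35 °C
Reagents that add atoms: none
Why: Intramolecular aldol condensation of the ethyl ketone onto the aldehyde (the only six-membered mode) gives the 2-methyl enone; dilute base is chosen to leave the γ stereocentre untouched.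

**Step 3**
Reactants: 5 prop-2-yn-1-ol; 6 vinylmagnesium chloride
Product: 8 (2Z)-2-ethenyl-3-iodoprop-2-en-1-ol, via magnesium chelate 7 (not isolated)
Conditions: CH2=CHMgCl (2.5 equiv), THF–cyclohexane, reflux; then I2, THF, −78 → 0 °C
Reagents that add atoms: iodine, SMILES II
Why: Alkoxide-directed anti-carbomagnesiation puts the vinyl group on the carbinol-bearing alkyne carbon and magnesium on the terminal carbon cis to CH2O (five-membered chelate); iodinolysis with retention fixes the Z geometry that the s-cis diene needs.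

**Step 4**
Reactants: 8 (2Z)-2-ethenyl-3-iodoprop-2-en-1-ol
Product: 9 tert-butyl{[(2Z)-2-ethenyl-3-iodoprop-2-en-1-yl]oxy}diphenylsilane
Conditions: TBDPSCl, imidazole, CH2Cl2, 0 °C → rt
Reagents that add atoms: tert-butyl(chloro)diphenylsilane, SMILES CC(C)(C)[Si](Cl)(c1ccccc1)c1ccccc1
Why: Standard silylation of a primary allylic alcohol; the bulky, acid-stable silyl ether masks the future C17 oxygen.

**Step 5**
Reactants: 9 tert-butyl{[(2Z)-2-ethenyl-3-iodoprop-2-en-1-yl]oxy}diphenylsilane; 10 rac-tert-butyl(but-3-yn-2-yloxy)dimethylsilane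
Product: 11 (3Z)-7-[(tert-butyldimethylsilyl)oxy]-3-{[(tert-butyldiphenylsilyl)oxy]methyl}octa-1,3-dien-5-yne
Conditions: Pd(PPh3)2Cl2 (3 mol%), CuI (6 mol%), Et3N, THF, rt
Reagents that add atoms: none
Why: Sonogashira coupling of an alkenyl iodide proceeds with retention of alkene geometry and brings in C11, C12, C13 and CH3-16.

**Step 6**
Reactants: 4 (4S)-4-{[(tert-butyldiphenylsilyl)oxy]methyl}-2-methylcyclohex-2-en-1-one; 11 (3Z)-7-[(tert-butyldimethylsilyl)oxy]-3-{[(tert-butyldiphenylsilyl)oxy]methyl}octa-1,3-dien-5-yne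
Product: 12 13-[(tert-butyldimethylsilyl)oxy]-17,19-bis[(tert-butyldiphenylsilyl)oxy]-14,15,18-trinorlabd-7-en-11-yn-1-one (4α-H; 5β-H; 9β-H; 10β-CH3; C13 epimers)
Conditions: EtAlCl2 (0.5 equiv), CH2Cl2–toluene, −40 → 0 °C
Reagents that add atoms: none
Why: Lewis-acid-promoted Diels–Alder reaction; the diene should add suprafacially (cis fusion) to the enone face anti to the C4 silyloxymethyl group and endo to the C1 carbonyl (C11 cis to C1, so H9 cis to CH3-20), with C6 bonding to C5 because the alkynyl-substituted terminus C9 best carries the developing positive charge.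

**Step 7**
Reactants: 12 13-[(tert-butyldimethylsilyl)oxy]-17,19-bis[(tert-butyldiphenylsilyl)oxy]-14,15,18-trinorlabd-7-en-11-yn-1-one
Product: 14 13-[(tert-butyldimethylsilyl)oxy]-17,19-bis[(tert-butyldiphenylsilyl)oxy]-14,15,18-trinorlabd-7-en-11-yne, via tosylhydrazone 13 (not isolated)
Conditions: TsNHNH2, THF, 4 Å MS, 60 °C; then catecholborane, CHCl3, 0 °C → rt; NaOAc·3H2O, 60 °C
Reagents that add atoms: none
Why: Tosylhydrazone reduction (hydride addition, loss of sulfinate, loss of N2 from the alkyl diazene) turns the C1 ketone into CH2 under near-neutral conditions that spare the silyl ethers, the alkyne and the C7=C8 bond.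

**Step 8**
Reactants: 14 13-[(tert-butyldimethylsilyl)oxy]-17,19-bis[(tert-butyldiphenylsilyl)oxy]-14,15,18-trinorlabd-7-en-11-yne
Product: 15 17,19-bis[(tert-butyldiphenylsilyl)oxy]-14,15,18-trinorlabd-7-en-11-yn-13-ol (C13 epimers)
Conditions: PPTS, EtOH, 45 °C
Reagents that add atoms: none
Why: Acid-catalysed solvolysis removes the tert-butyldimethylsilyl ether far faster than the two tert-butyldiphenylsilyl ethers.

**Step 9**
Reactants: 15 17,19-bis[(tert-butyldiphenylsilyl)oxy]-14,15,18-trinorlabd-7-en-11-yn-13-ol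
Product: 16 (11E)-17,19-bis[(tert-butyldiphenylsilyl)oxy]-14,15,18-trinorlabda-7,11-dien-13-ol (C13 epimers)
Conditions: NaAlH2(OCH2CH2OMe)2, THF, 0 °C → rt
Reagents that add atoms: none
Why: Alkoxide-directed trans-hydroalumination of a propargylic alcohol gives the (E)-allylic alcohol only; isolated alkenes are not reduced.

**Step 10**
Reactants: 16 (11E)-17,19-bis[(tert-butyldiphenylsilyl)oxy]-14,15,18-trinorlabda-7,11-dien-13-ol
Product: 17 (11E)-13-chloro-17,19-bis[(tert-butyldiphenylsilyl)oxy]-14,15,18-trinorlabda-7,11-diene (C13 epimers)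
Conditions: MsCl, 2,4,6-collidine, LiCl, DMF, 0 °C
Reagents that add atoms: lithium chloride, SMILES [Li+].[Cl-]
Why: Mesylation and chloride displacement at the unhindered C13 carbinol under buffered conditions give the secondary allylic chloride; its C13 configuration does not matter for the next step.

**Step 11**
Reactants: 17 (11E)-13-chloro-17,19-bis[(tert-butyldiphenylsilyl)oxy]-14,15,18-trinorlabda-7,11-diene; 18 (1,3-dioxolan-2-ylmethyl)zinc bromide
Product: 19 (11E,13R)-17,19-bis[(tert-butyldiphenylsilyl)oxy]-15,15-(ethylenedioxy)-18-norlabda-7,11-diene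
Conditions: NiCl2·DME (5 mol%), (S,S)-2,6-bis(4-phenethyl-4,5-dihydrooxazol-2-yl)pyridine (5.5 mol%), NaCl (4 equiv), DMA–DMF (1:1), −10 °C
Reagents that add atoms: none
Why: The nickel catalyst takes chloride from either enantiomer of 17 to give a common allyl radical/π-allylnickel species across C11–C12–C13, transmetalation from zinc delivers the dioxolanylmethyl group, and reductive elimination forms C13–C14; the closest known reaction type is the nickel/pybox enantioconvergent Negishi coupling of racemic secondary allylic chlorides with alkylzinc halides. No ring is closed. The new C13 centre is set by the chiral ligand (catalyst control), because the ring stereocentres are remote and the C13 configuration of 17 is erased in the allyl intermediate. Regioselectivity for C13 over C11 is needed and is secured by the branched ring carbon C9 on C11 against a single methyl on C13, so the bond should form at the less hindered terminus with the double bond left E at C11=C12. The silyl ethers and the trisubstituted C7=C8 bond are inert to the alkylzinc reagent and the catalyst.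

**Step 12**
Reactants: 19 (11E,13R)-17,19-bis[(tert-butyldiphenylsilyl)oxy]-15,15-(ethylenedioxy)-18-norlabda-7,11-diene
Product: 20 (13S)-17,19-bis[(tert-butyldiphenylsilyl)oxy]-15,15-(ethylenedioxy)-18-norlabd-7-ene
Conditions: H2 (3 atm), RhCl(PPh3)3 (10 mol%), benzene–EtOH, rt
Reagents that add atoms: none
Why: Homogeneous hydrogenation with RhCl(PPh3)3 reduces the 1,2-disubstituted C11=C12 bond and should leave the trisubstituted C7=C8 bond; C13 is unchanged in space and its descriptor becomes S only because C12 loses priority.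

**Step 13**
Reactants: 20 (13S)-17,19-bis[(tert-butyldiphenylsilyl)oxy]-15,15-(ethylenedioxy)-18-norlabd-7-ene
Product: 21 (13S)-15,15-(ethylenedioxy)-18-norlabd-7-ene-17,19-diol
Conditions: Bu4NF, THF, rt
Reagents that add atoms: none
Why: Fluoride cleaves both silyl ethers; the dioxolane is stable to it.

**Step 14**
Reactants: 21 (13S)-15,15-(ethylenedioxy)-18-norlabd-7-ene-17,19-diol
Product: 22 (13S)-15,15-(ethylenedioxy)-19-hydroxy-18-norlabd-7-en-17-al
Conditions: MnO2, CH2Cl2, rt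
Reagents that add atoms: none
Why: MnO2 oxidises the allylic C17 alcohol and not the saturated C19 alcohol, which differentiates the two primary hydroxyl groups.

**Step 15**
Reactants: 22 (13S)-15,15-(ethylenedioxy)-19-hydroxy-18-norlabd-7-en-17-al
Product: 24 (13S)-15,15-(ethylenedioxy)-18-norlabd-8(17)-en-19-ol, via tosylhydrazone 23 (not isolated)
Conditions: TsNHNH2, THF, rt; then catecholborane, CHCl3, 0 °C; NaOAc·3H2O, 60 °C
Reagents that add atoms: none
Why: Reductive 1,3-transposition of an α,β-unsaturated tosylhydrazone: 1,2-hydride addition and loss of sulfinate give an allylic diazene whose retro-ene loss of N2 delivers hydrogen to C7 and moves the double bond to C8=C17.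

**Step 16**
Reactants: 24 (13S)-15,15-(ethylenedioxy)-18-norlabd-8(17)-en-19-ol
Product: 25 (13S)-15,15-(ethylenedioxy)-18-norlabd-8(17)-en-19-al
Conditions: Dess–Martin periodinane, CH2Cl2, 0 °C → rt
Reagents that add atoms: none
Why: Dess–Martin oxidation of a primary alcohol to the aldehyde under conditions that leave the alkene and the acetal alone.

**Step 17**
Reactants: 25 (13S)-15,15-(ethylenedioxy)-18-norlabd-8(17)-en-19-al
Product: 26 (4S,13S)-15,15-(ethylenedioxy)labd-8(17)-en-19-al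
Conditions: KOtBu, THF, −20 °C; MeI, −20 → 0 °C
Reagents that add atoms: iodomethane, SMILES CI
Why: Enolate C-methylation; the equatorial C9 side chain should hold ring A in the chair with CH3-20 axial, so MeI enters C4 equatorially from the α face, away from the syn-axial CH3-20, giving 4α-CH3 and 4β-CHO.

**Step 18**
Reactants: 26 (4S,13S)-15,15-(ethylenedioxy)labd-8(17)-en-19-al
Product: 27 (4S,13S)-15,15-(ethylenedioxy)labd-8(17)-en-19-oic acid
Conditions: NaClO2, NaH2PO4, 2-methyl-2-butene, t-BuOH–H2O, 0 °C → rt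
Reagents that add atoms: sodium chlorite, SMILES [Na+].[O-]Cl=O
Why: Pinnick oxidation converts the hindered neopentyl aldehyde to the acid; the alkene scavenger protects the exocyclic methylene from hypochlorous acid.

**Step 19**
Reactants: 27 (4S,13S)-15,15-(ethylenedioxy)labd-8(17)-en-19-oic acid
Product: 29 (4S,5S,9R,10R,13S)-15-hydroxylabd-8(17)-en-19-oic acid, via aldehyde 28 (not isolated)
Conditions: AcOH–H2O–THF (3:1:1), 55 °C; concentrate; then NaBH4, MeOH, 0 °C
Reagents that add atoms: water, SMILES O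
Why: Mild acetal hydrolysis followed by borohydride reduction gives the C15 alcohol; neither step should touch the exocyclic alkene or the hindered acid.

**Step 20**
Reactants: 29 (4S,5S,9R,10R,13S)-15-hydroxylabd-8(17)-en-19-oic acid; 30 2,2-dimethyl-1,3-dioxane-4,6-dione (Meldrum's acid); 31 3,4-dihydroxybenzaldehyde
Product: 33 target caffeate, via malonic half-ester 32 (not isolated)
Conditions: 30, toluene, 110 °C; then 31, pyridine, piperidine (cat.), 50 °C
Reagents that add atoms: none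
Why: The acylketene from thermolysis of Meldrum's acid acylates the primary C15 alcohol (the tertiary C19 acid is a spectator), and Knoevenagel–Doebner condensation with decarboxylation gives the (E)-caffeate without protecting the catechol.

**Compound list**

1 | 3-[(tert-butyldiphenylsilyl)oxy]propanal | O=CCCO[Si](c1ccccc1)(c1ccccc1)C(C)(C)C | starting material
2 | pent-1-en-3-one | C=CC(=O)CC | starting material
3 | (2R)-2-{[(tert-butyldiphenylsilyl)oxy]methyl}-5-oxoheptanal | O=C[C@@H](CO[Si](c1ccccc1)(c1ccccc1)C(C)(C)C)CCC(=O)CC | intermediate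
4 | (4S)-4-{[(tert-butyldiphenylsilyl)oxy]methyl}-2-methylcyclohex-2-en-1-one | CC1=C[C@@H](CO[Si](c2ccccc2)(c2ccccc2)C(C)(C)C)CCC1=O | intermediate
5 | prop-2-yn-1-ol | C#CCO | starting material
6 | vinylmagnesium chloride | C=C[Mg]Cl | starting material
7 | 3-ethenyl-2,5-dihydro-1,2-oxamagnesole (magnesium chelate) | C=CC1=C[Mg]OC1 | intermediate
8 | (2Z)-2-ethenyl-3-iodoprop-2-en-1-ol | C=C/C(CO)=C/I | intermediate
9 | tert-butyl{[(2Z)-2-ethenyl-3-iodoprop-2-en-1-yl]oxy}diphenylsilane | C=C/C(CO[Si](c1ccccc1)(c1ccccc1)C(C)(C)C)=C/I | intermediate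
10 | rac-tert-butyl(but-3-yn-2-yloxy)dimethylsilane | C#CC(C)O[Si](C)(C)C(C)(C)C | starting material
11 | (3Z)-7-[(tert-butyldimethylsilyl)oxy]-3-{[(tert-butyldiphenylsilyl)oxy]methyl}octa-1,3-dien-5-yne (racemic at C7) | C=C/C(CO[Si](c1ccccc1)(c1ccccc1)C(C)(C)C)=C/C#CC(C)O[Si](C)(C)C(C)(C)C | intermediate
12 | 13-[(tert-butyldimethylsilyl)oxy]-17,19-bis[(tert-butyldiphenylsilyl)oxy]-14,15,18-trinorlabd-7-en-11-yn-1-one (4α-H, 5β-H, 9β-H, 10β-CH3; C13 epimers) | CC(C)(C)[Si](c1ccccc1)(c1ccccc1)OCC1=CC[C@H]2[C@](C)(C(=O)CC[C@@H]2CO[Si](c2ccccc2)(c2ccccc2)C(C)(C)C)[C@@H]1C#CC(C)O[Si](C)(C)C(C)(C)C | intermediate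
13 | C1 4-methylbenzenesulfonylhydrazone of 12 | CC(C)(C)[Si](c1ccccc1)(c1ccccc1)OCC1=CC[C@H]2[C@](C)(C(=NNS(=O)(=O)c3ccc(C)cc3)CC[C@@H]2CO[Si](c2ccccc2)(c2ccccc2)C(C)(C)C)[C@@H]1C#CC(C)O[Si](C)(C)C(C)(C)C | intermediate
14 | 13-[(tert-butyldimethylsilyl)oxy]-17,19-bis[(tert-butyldiphenylsilyl)oxy]-14,15,18-trinorlabd-7-en-11-yne (ring configuration as in 12; C13 epimers) | CC(C)(C)[Si](c1ccccc1)(c1ccccc1)OCC1=CC[C@H]2[C@](C)(CCC[C@@H]2CO[Si](c2ccccc2)(c2ccccc2)C(C)(C)C)[C@@H]1C#CC(C)O[Si](C)(C)C(C)(C)C | intermediate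
15 | 17,19-bis[(tert-butyldiphenylsilyl)oxy]-14,15,18-trinorlabd-7-en-11-yn-13-ol (C13 epimers) | CC(C)(C)[Si](c1ccccc1)(c1ccccc1)OCC1=CC[C@H]2[C@](C)(CCC[C@@H]2CO[Si](c2ccccc2)(c2ccccc2)C(C)(C)C)[C@@H]1C#CC(C)O | intermediate
16 | (11E)-17,19-bis[(tert-butyldiphenylsilyl)oxy]-14,15,18-trinorlabda-7,11-dien-13-ol (C13 epimers) | CC(C)(C)[Si](c1ccccc1)(c1ccccc1)OCC1=CC[C@H]2[C@](C)(CCC[C@@H]2CO[Si](c2ccccc2)(c2ccccc2)C(C)(C)C)[C@@H]1/C=C/C(C)O | intermediate
17 | (11E)-13-chloro-17,19-bis[(tert-butyldiphenylsilyl)oxy]-14,15,18-trinorlabda-7,11-diene (C13 epimers) | CC(C)(C)[Si](c1ccccc1)(c1ccccc1)OCC1=CC[C@H]2[C@](C)(CCC[C@@H]2CO[Si](c2ccccc2)(c2ccccc2)C(C)(C)C)[C@@H]1/C=C/C(C)Cl | intermediate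
18 | (1,3-dioxolan-2-ylmethyl)zinc bromide | Br[Zn]CC1OCCO1 | starting material
19 | (11E,13R)-17,19-bis[(tert-butyldiphenylsilyl)oxy]-15,15-(ethylenedioxy)-18-norlabda-7,11-diene | CC(C)(C)[Si](c1ccccc1)(c1ccccc1)OCC1=CC[C@H]2[C@](C)(CCC[C@@H]2CO[Si](c2ccccc2)(c2ccccc2)C(C)(C)C)[C@@H]1/C=C/[C@H](C)CC1OCCO1 | intermediate
20 | (13S)-17,19-bis[(tert-butyldiphenylsilyl)oxy]-15,15-(ethylenedioxy)-18-norlabd-7-ene | CC(C)(C)[Si](c1ccccc1)(c1ccccc1)OCC1=CC[C@H]2[C@](C)(CCC[C@@H]2CO[Si](c2ccccc2)(c2ccccc2)C(C)(C)C)[C@@H]1CC[C@H](C)CC1OCCO1 | intermediate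
21 | (13S)-15,15-(ethylenedioxy)-18-norlabd-7-ene-17,19-diol | OCC1=CC[C@H]2[C@](C)(CCC[C@@H]2CO)[C@@H]1CC[C@H](C)CC1OCCO1 | intermediate
22 | (13S)-15,15-(ethylenedioxy)-19-hydroxy-18-norlabd-7-en-17-al | O=CC1=CC[C@H]2[C@](C)(CCC[C@@H]2CO)[C@@H]1CC[C@H](C)CC1OCCO1 | intermediate
23 | C17 4-methylbenzenesulfonylhydrazone of 22 | Cc1ccc(cc1)S(=O)(=O)NN=CC1=CC[C@H]2[C@](C)(CCC[C@@H]2CO)[C@@H]1CC[C@H](C)CC1OCCO1 | intermediate
24 | (13S)-15,15-(ethylenedioxy)-18-norlabd-8(17)-en-19-ol | C=C1CC[C@H]2[C@](C)(CCC[C@@H]2CO)[C@@H]1CC[C@H](C)CC1OCCO1 | intermediate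
25 | (13S)-15,15-(ethylenedioxy)-18-norlabd-8(17)-en-19-al (4α-H) | C=C1CC[C@H]2[C@](C)(CCC[C@@H]2C=O)[C@@H]1CC[C@H](C)CC1OCCO1 | intermediate
26 | (4S,13S)-15,15-(ethylenedioxy)labd-8(17)-en-19-al (4α-CH3, 5β-H, 9β-H) | C=C1CC[C@H]2[C@](C)(CCC[C@]2(C)C=O)[C@@H]1CC[C@H](C)CC1OCCO1 | intermediate
27 | (4S,13S)-15,15-(ethylenedioxy)labd-8(17)-en-19-oic acid | C=C1CC[C@H]2[C@](C)(CCC[C@]2(C)C(=O)O)[C@@H]1CC[C@H](C)CC1OCCO1 | intermediate
28 | (4S,13S)-15-oxolabd-8(17)-en-19-oic acid | C=C1CC[C@H]2[C@](C)(CCC[C@]2(C)C(=O)O)[C@@H]1CC[C@H](C)CC=O | intermediate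
29 | (4S,5S,9R,10R,13S)-15-hydroxylabd-8(17)-en-19-oic acid | C=C1CC[C@H]2[C@](C)(CCC[C@]2(C)C(=O)O)[C@@H]1CC[C@H](C)CCO | intermediate
30 | 2,2-dimethyl-1,3-dioxane-4,6-dione (Meldrum's acid) | CC1(C)OC(=O)CC(=O)O1 | starting material
31 | 3,4-dihydroxybenzaldehyde | O=Cc1ccc(O)c(O)c1 | starting material
32 | (4S,5S,9R,10R,13S)-15-[(carboxyacetyl)oxy]labd-8(17)-en-19-oic acid | C=C1CC[C@H]2[C@](C)(CCC[C@]2(C)C(=O)O)[C@@H]1CC[C@H](C)CCOC(=O)CC(=O)O | intermediate
33 | (4S,5S,9R,10R,13S)-15-{[(2E)-3-(3,4-dihydroxyphenyl)prop-2-enoyl]oxy}labd-8(17)-en-19-oic acid | C=C1CC[C@H]2[C@](C)(CCC[C@]2(C)C(=O)O)[C@@H]1CC[C@H](C)CCOC(=O)/C=C/c1ccc(O)c(O)c1 | target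

**Count and risks**

Total step count: 20. Longest linear sequence: 18 steps (steps 3 to 20).

Step 6 (cycloaddition). What may go wrong: the Lewis acid may ionise the propargylic or allylic silyl ether of the dienyne, C9 may compete with C6 for bonding to C5, or the diene may add partly syn to the C4 substituent (that adduct is a diastereomer and would be removed by chromatography at the cost of material). The fallback leaves the alkyne out of the cycloaddition and builds C11=C12 afterwards by olefination. It sets out from 5 (and uses 4) and returns at 16. Chelate 7 is alkylated with benzyl chloromethyl ether (CuI cat.) instead of being iodinated, to give (2Z)-4-(benzyloxy)-2-ethenylbut-2-en-1-ol F1. Silylation gives tert-butyl{[(2Z)-4-(benzyloxy)-2-ethenylbut-2-en-1-yl]oxy}diphenylsilane F2, a plain 1-alkyl diene. Its EtAlCl2-promoted cycloaddition with 4 gives 11-(benzyloxy)-17,19-bis[(tert-butyldiphenylsilyl)oxy]-12,13,14,15,16,18-hexanorlabd-7-en-1-one F3. The C1 tosylhydrazone F4 and catecholborane give the 1-deoxo benzyl ether F5. DDQ in wet CH2Cl2 under 525 nm light removes the benzyl group to give the C11 alcohol F6, and Dess–Martin oxidation gives the C11 aldehyde F7. Wittig reaction with 1-(triphenylphosphoranylidene)propan-2-one gives the (11E)-en-13-one F8, and NaBH4/CeCl3·7H2O reduces it to 16.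

Step 11 (key coupling). What may go wrong: loss of a β-alkoxide from the acetal-bearing organozinc or organonickel species, weak catalyst control at C13, or competing elimination of the allylic chloride to a diene. The fallback makes C13–C14 by olefination and sets C13 by directed hydrogenation. It sets out from 16 and returns at 20. Hydrogenation of 16 (H2, RhCl(PPh3)3) gives the saturated 13-ol F9, and Dess–Martin oxidation gives the methyl ketone F10. Horner–Wadsworth–Emmons reaction with triethyl phosphonoacetate (NaH, THF) gives the (13E)-enoate F11, the Z isomer being removed by chromatography. iBu2AlH gives the allylic alcohol F12. Ru(OAc)2[(R)-BINAP] with H2 (30 atm, MeOH), the hydrogenation known for geraniol-type allylic alcohols that leaves isolated alkenes alone, gives the (13S)-15-alcohol F13. Dess–Martin oxidation gives the 15-aldehyde F14, and ethylene glycol with PPTS in benzene gives 20.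

Step 17 (C4 methylation). What may go wrong: O-methylation of the aldehyde enolate, or methylation from the β face if the other chair of ring A reacts. The fallback builds the quaternary centre at the nitrile oxidation level, where the small linear anion is alkylated equatorially with high reliability. It sets out from 25 and returns at 26. NH2OH·HCl in pyridine gives the oxime F15, and dehydration with acetic anhydride gives the 19-nitrile F16. LiN(iPr)2 then MeI (THF, −78 °C) gives the 4α-methyl-4β-nitrile F17. iBu2AlH (toluene, −78 °C) and buffered hydrolysis of the imine give 26.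

**Further compounds**

F1 | step 6 | (2Z)-4-(benzyloxy)-2-ethenylbut-2-en-1-ol | C=C/C(CO)=C/COCc1ccccc1
F2 | step 6 | tert-butyl{[(2Z)-4-(benzyloxy)-2-ethenylbut-2-en-1-yl]oxy}diphenylsilane | C=C/C(CO[Si](c1ccccc1)(c1ccccc1)C(C)(C)C)=C/COCc1ccccc1
F3 | step 6 | 11-(benzyloxy)-17,19-bis[(tert-butyldiphenylsilyl)oxy]-12,13,14,15,16,18-hexanorlabd-7-en-1-one (4α-H, 5β-H, 9β-H) | CC(C)(C)[Si](c1ccccc1)(c1ccccc1)OCC1=CC[C@H]2[C@](C)(C(=O)CC[C@@H]2CO[Si](c2ccccc2)(c2ccccc2)C(C)(C)C)[C@@H]1COCc1ccccc1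
F4 | step 6 | C1 4-methylbenzenesulfonylhydrazone of F3 | CC(C)(C)[Si](c1ccccc1)(c1ccccc1)OCC1=CC[C@H]2[C@](C)(C(=NNS(=O)(=O)c3ccc(C)cc3)CC[C@@H]2CO[Si](c2ccccc2)(c2ccccc2)C(C)(C)C)[C@@H]1COCc1ccccc1
F5 | step 6 | 11-(benzyloxy)-17,19-bis[(tert-butyldiphenylsilyl)oxy]-12,13,14,15,16,18-hexanorlabd-7-ene | CC(C)(C)[Si](c1ccccc1)(c1ccccc1)OCC1=CC[C@H]2[C@](C)(CCC[C@@H]2CO[Si](c2ccccc2)(c2ccccc2)C(C)(C)C)[C@@H]1COCc1ccccc1
F6 | step 6 | 17,19-bis[(tert-butyldiphenylsilyl)oxy]-12,13,14,15,16,18-hexanorlabd-7-en-11-ol | CC(C)(C)[Si](c1ccccc1)(c1ccccc1)OCC1=CC[C@H]2[C@](C)(CCC[C@@H]2CO[Si](c2ccccc2)(c2ccccc2)C(C)(C)C)[C@@H]1CO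
F7 | step 6 | 17,19-bis[(tert-butyldiphenylsilyl)oxy]-12,13,14,15,16,18-hexanorlabd-7-en-11-al | CC(C)(C)[Si](c1ccccc1)(c1ccccc1)OCC1=CC[C@H]2[C@](C)(CCC[C@@H]2CO[Si](c2ccccc2)(c2ccccc2)C(C)(C)C)[C@@H]1C=O
F8 | step 6 | (11E)-17,19-bis[(tert-butyldiphenylsilyl)oxy]-14,15,18-trinorlabda-7,11-dien-13-one | CC(C)(C)[Si](c1ccccc1)(c1ccccc1)OCC1=CC[C@H]2[C@](C)(CCC[C@@H]2CO[Si](c2ccccc2)(c2ccccc2)C(C)(C)C)[C@@H]1/C=C/C(C)=O
F9 | step 11 | 17,19-bis[(tert-butyldiphenylsilyl)oxy]-14,15,18-trinorlabd-7-en-13-ol (C13 epimers) | CC(C)(C)[Si](c1ccccc1)(c1ccccc1)OCC1=CC[C@H]2[C@](C)(CCC[C@@H]2CO[Si](c2ccccc2)(c2ccccc2)C(C)(C)C)[C@@H]1CCC(C)O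
F10 | step 11 | 17,19-bis[(tert-butyldiphenylsilyl)oxy]-14,15,18-trinorlabd-7-en-13-one | CC(C)(C)[Si](c1ccccc1)(c1ccccc1)OCC1=CC[C@H]2[C@](C)(CCC[C@@H]2CO[Si](c2ccccc2)(c2ccccc2)C(C)(C)C)[C@@H]1CCC(C)=O
F11 | step 11 | ethyl (13E)-17,19-bis[(tert-butyldiphenylsilyl)oxy]-18-norlabda-7,13-dien-15-oate | CC(C)(C)[Si](c1ccccc1)(c1ccccc1)OCC1=CC[C@H]2[C@](C)(CCC[C@@H]2CO[Si](c2ccccc2)(c2ccccc2)C(C)(C)C)[C@@H]1CC/C(C)=C/C(=O)OCC
F12 | step 11 | (13E)-17,19-bis[(tert-butyldiphenylsilyl)oxy]-18-norlabda-7,13-dien-15-ol | CC(C)(C)[Si](c1ccccc1)(c1ccccc1)OCC1=CC[C@H]2[C@](C)(CCC[C@@H]2CO[Si](c2ccccc2)(c2ccccc2)C(C)(C)C)[C@@H]1CC/C(C)=C/CO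
F13 | step 11 | (13S)-17,19-bis[(tert-butyldiphenylsilyl)oxy]-18-norlabd-7-en-15-ol | CC(C)(C)[Si](c1ccccc1)(c1ccccc1)OCC1=CC[C@H]2[C@](C)(CCC[C@@H]2CO[Si](c2ccccc2)(c2ccccc2)C(C)(C)C)[C@@H]1CC[C@H](C)CCO
F14 | step 11 | (13S)-17,19-bis[(tert-butyldiphenylsilyl)oxy]-18-norlabd-7-en-15-al | CC(C)(C)[Si](c1ccccc1)(c1ccccc1)OCC1=CC[C@H]2[C@](C)(CCC[C@@H]2CO[Si](c2ccccc2)(c2ccccc2)C(C)(C)C)[C@@H]1CC[C@H](C)CC=O
F15 | step 17 | oxime of 25 | C=C1CC[C@H]2[C@](C)(CCC[C@@H]2C=NO)[C@@H]1CC[C@H](C)CC1OCCO1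
F16 | step 17 | (13S)-15,15-(ethylenedioxy)-18-norlabd-8(17)-ene-19-nitrile (4α-H) | C=C1CC[C@H]2[C@](C)(CCC[C@@H]2C#N)[C@@H]1CC[C@H](C)CC1OCCO1
F17 | step 17 | (4S,13S)-15,15-(ethylenedioxy)labd-8(17)-ene-19-nitrile | C=C1CC[C@H]2[C@](C)(CCC[C@]2(C)C#N)[C@@H]1CC[C@H](C)CC1OCCO1
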